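**Retrosynthetic overview**
- The C8–OMe is made last: O‑methylation of a cis‑8‑ol, from catalyst‑controlled reduction of an 8‑ketone that is carried through the route as an ethylene ketal.
- The N‑methoxy‑4‑pyridone ring comes from cyclocondensation of a 1,3,5‑triketone with MeONH2 (forms N1–C2 and N1–C8a).
- The triketone comes from two Claisen‑type acylations: enolate + methoxyacetyl chloride (C4–C4a), then β‑diketone dianion + an acetyl donor (C2–C3).
- C5 is set by Cu‑catalysed asymmetric conjugate addition of 5‑phenylpentyl‑MgBr to the mono‑ketal of cyclohex‑3‑ene‑1,2‑dione; the ketal carries the C8 oxygen and blocks the second α‑position.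
- Ring order: the carbocycle is purchased; the pyridone ring is the only ring formed.

Assumptions (one line each):
- Compound 1 is a catalogue item; if not, it is one step from cyclohexane‑1,2‑dione and ethylene glycol (TsOH).
- I cannot state from memory which TaniaPhos enantiomer gives the S adduct on this enone; the enantiomer that gives 8S is used, assigned on the first run.
- Numbered compounds are substrates, intermediates and carbon‑contributing reagents; catalysts, solvents and water are not numbered.

**Step 1**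
Reactants: 1, 1,4‑dioxaspiro[4.5]decan‑6‑one
Product: 2, 1,4‑dioxaspiro[4.5]dec‑7‑en‑6‑one
Conditions: LDA, TMSCl, THF, −78 °C; then Pd(OAc)2 (cat.), O2, DMSO, rt (crude silyl enol ether telescoped)
Reagents that add atoms: none
Why: Saegusa–Ito dehydrogenation; the ketal carbon has no hydrogens, so only one silyl enol ether and one enone can form, and no stereocentre is involved.

**Step 2**
Reactants: 2; 3, (5‑bromopentyl)benzene (as its Grignard reagent); 4, methoxyacetyl chloride
Product: 5, (8S)‑7‑(2‑methoxyacetyl)‑8‑(5‑phenylpentyl)‑1,4‑dioxaspiro[4.5]decan‑6‑one (C7 is enolised and not a fixed stereocentre)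
Conditions: 3, Mg, Et2O; CuCl (5 mol %), TaniaPhos (6 mol %), Et2O, −60 → 0 °C; then 4 (1.5 equiv), −78 → 0 °C
Reagents that add atoms: 5‑phenylpentylmagnesium bromide (from 3), Br[Mg]CCCCCc1ccccc1; methoxyacetyl chloride, COCC(Cl)=O
Why: Cu‑catalysed asymmetric conjugate addition in which the chiral ferrocenyl diphosphine selects the β‑face and sets the 8S centre (future C5), followed by Claisen‑type C‑acylation of the regiodefined magnesium enolate.

**Step 3**
Reactants: 5; 6, N‑methoxy‑N‑methylacetamide
Product: 7, (8S)‑7‑(2‑methoxy‑3‑oxobutanoyl)‑8‑(5‑phenylpentyl)‑1,4‑dioxaspiro[4.5]decan‑6‑one (tautomer mixture)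
Conditions: LDA (2.3 equiv), THF, −78 → −20 °C; then 6, −78 °C → rt; aq NH4Cl
Reagents that add atoms: N‑methoxy‑N‑methylacetamide, CC(=O)N(C)OC (acetyl group)
Why: Harris‑type acylation of a β‑diketone dianion; the second deprotonation can only occur at CH2OMe, that carbanion is acetylated, the Weinreb amide prevents over‑addition, and the 8S centre is not acidic.

**Step 4**
Reactants: 7; 8, O‑methylhydroxylamine hydrochloride
Product: 9, (5S)‑1,3‑dimethoxy‑2‑methyl‑5‑(5‑phenylpentyl)‑6,7‑dihydro‑1H‑spiro[quinoline‑8,2'‑[1,3]dioxolan]‑4(5H)‑one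
Conditions: MeONH2·HCl (1.5 equiv), pyridine, EtOH, 80 °C
Reagents that add atoms: O‑methylhydroxylamine hydrochloride, CON.Cl (N–OMe unit)
Why: Paal–Knorr‑type 1,5‑dicarbonyl cyclocondensation in which nitrogen condenses with the acetyl and ring carbonyls to give the N‑methoxy‑4‑pyridone; the O‑methyl group blocks isoxazole formation and the buffered medium keeps the dioxolane.

**Step 5**
Reactants: 9
Product: 10, (5S)‑1,3‑dimethoxy‑2‑methyl‑5‑(5‑phenylpentyl)‑6,7‑dihydroquinoline‑4,8(1H,5H)‑dione
Conditions: 3 M HCl, THF, 60 °C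
Reagents that add atoms: water, O (ketone oxygen)
Why: Acid‑catalysed ketal hydrolysis; the N–OMe and 3‑OMe groups are acid‑stable, and C5–H is not epimerised because enolising it would break the pyridone conjugation.

**Step 6**
Reactants: 10
Product: 11, (5S,8R)‑8‑hydroxy‑1,3‑dimethoxy‑2‑methyl‑5‑(5‑phenylpentyl)‑5,6,7,8‑tetrahydroquinolin‑4(1H)‑one (cis)
Conditions: RuCl[(R,R)‑TsDPEN](p‑cymene) (2 mol %), HCO2H/Et3N (5:2), CH2Cl2, 30 °C
Reagents that add atoms: none
Why: Noyori–Ikariya asymmetric transfer hydrogenation of a tetralone‑type conjugated ketone; the (R,R) catalyst gives the 8R carbinol (same sense as 1‑tetralone to (R)‑1‑tetralol), with hydride arriving anti to the C5 chain, so catalyst and substrate are matched for the cis product.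

**Step 7**
Reactants: 11; 12, iodomethane
Product: 13, waltherione H, (5S,8R)‑1,3,8‑trimethoxy‑2‑methyl‑5‑(5‑phenylpentyl)‑5,6,7,8‑tetrahydroquinolin‑4(1H)‑one
Conditions: NaH (1.2 equiv), MeI (3 equiv), THF, 0 °C → rt
Reagents that add atoms: iodomethane, CI
Why: Williamson etherification of the secondary alkoxide; no bond to either stereocentre is broken, and NaH at 0 °C does not deprotonate the pyridone 2‑methyl or C8–H.

**Compound list**
1 | 1,4‑dioxaspiro[4.5]decan‑6‑one | O=C1CCCCC12OCCO2 | starting material
2 | 1,4‑dioxaspiro[4.5]dec‑7‑en‑6‑one | O=C1C=CCCC12OCCO2 | intermediate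
3 | (5‑bromopentyl)benzene | BrCCCCCc1ccccc1 | starting material
4 | methoxyacetyl chloride | COCC(Cl)=O | starting material
5 | (8S)‑7‑(2‑methoxyacetyl)‑8‑(5‑phenylpentyl)‑1,4‑dioxaspiro[4.5]decan‑6‑one | O=C1C(C(=O)COC)[C@@H](CCCCCc2ccccc2)CCC13OCCO3 | intermediate
6 | N‑methoxy‑N‑methylacetamide | CC(=O)N(C)OC | starting material
7 | (8S)‑7‑(2‑methoxy‑3‑oxobutanoyl)‑8‑(5‑phenylpentyl)‑1,4‑dioxaspiro[4.5]decan‑6‑one | O=C1C(C(=O)C(OC)C(C)=O)[C@@H](CCCCCc2ccccc2)CCC13OCCO3 | intermediate
8 | O‑methylhydroxylamine hydrochloride | CON.Cl | starting material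
9 | (5S)‑1,3‑dimethoxy‑2‑methyl‑5‑(5‑phenylpentyl)‑6,7‑dihydro‑1H‑spiro[quinoline‑8,2'‑[1,3]dioxolan]‑4(5H)‑one | COc1c(C)n(OC)c2c(c1=O)[C@@H](CCCCCc1ccccc1)CCC23OCCO3 | intermediate
10 | (5S)‑1,3‑dimethoxy‑2‑methyl‑5‑(5‑phenylpentyl)‑6,7‑dihydroquinoline‑4,8(1H,5H)‑dione | COc1c(C)n(OC)c2c(c1=O)[C@@H](CCCCCc1ccccc1)CCC2=O | intermediate
11 | (5S,8R)‑8‑hydroxy‑1,3‑dimethoxy‑2‑methyl‑5‑(5‑phenylpentyl)‑5,6,7,8‑tetrahydroquinolin‑4(1H)‑one | COc1c(C)n(OC)c2c(c1=O)[C@@H](CCCCCc1ccccc1)CC[C@H]2O | intermediate
12 | iodomethane | CI | starting material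
13 | waltherione H, (5S,8R)‑1,3,8‑trimethoxy‑2‑methyl‑5‑(5‑phenylpentyl)‑5,6,7,8‑tetrahydroquinolin‑4(1H)‑one | COc1c(C)n(OC)c2c(c1=O)[C@@H](CCCCCc1ccccc1)CC[C@H]2OC | target

**Totals**
Total steps: 7. Longest linear sequence: 7 (1 → 13).

**Three steps most likely to fail, with fallbacks**
1. Step 4 (MeONH2 cyclocondensation). It may stall at an open‑chain oxime ether or divert to the 4‑pyranone, because the ring carbonyl sits next to the ketal. Fallback: install the N–O bond by N‑oxidation instead.
   - Cyclodehydrate 7 to the fused 3‑methoxy‑2‑methyl‑4‑pyranone (TsOH, PhMe), then NH3 to the NH‑4‑pyridone.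
   - O‑benzylate (Ag2CO3, BnBr), oxidise with mCPBA to the pyridine N‑oxide, hydrogenolyse (H2, Pd/C) to the 1‑hydroxy‑4‑pyridone.
   - Methylate with MeI/K2CO3 to reach 9.
2. Step 2 (tandem asymmetric conjugate addition and C‑acylation on an untested α‑ketal enone). The ee, the sense of induction and C‑ versus O‑acylation are all uncertain. Fallback: run it stepwise with a different organometallic.
   - Cu(OTf)2 with the (S,R,R)‑Feringa phosphoramidite and bis(5‑phenylpentyl)zinc, then protic quench to the simple ketone; this ligand is reported to give (S)‑3‑ethylcyclohexanone from cyclohexenone.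
   - Crossed Claisen condensation with methyl methoxyacetate (NaH) to give 5; the ketal leaves only one enolisable α‑carbon, so regiochemistry is guaranteed.
3. Step 6 (transfer hydrogenation of a hindered, push–pull conjugated ketone beside N–OMe). Conversion or selectivity may be poor. Fallback: use substrate control instead of catalyst control.
   - L‑Selectride, expected to attack anti to the pseudoaxial C5 chain and give the cis alcohol.
   - If the trans alcohol dominates, Mitsunobu inversion at C8 (4‑nitrobenzoic acid, DIAD, PPh3; then K2CO3/MeOH) before the final methylation.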